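**Plan**
- **Cuts, in retrosynthetic order.** (a) The ketone carbon and the macrolactone carbonyl carbon of the ten-membered ring are rejoined as one tetrasubstituted enol-ether C=C, which folds that ring into a hexahydrochromene. (b) The exocyclic C=C between the butyrolactone α-carbon and the enol-ether carbon of the tetrahydrofuran is cut. (c) In the furopyran, the pyran O–CH bond at the ring fusion and the tetrahydrofuran O–C(sp2) bond are cut.
- **Forward order.** One C6 alcohol gives the aldehyde for both halves. East half: cyclopropenone, then furanone ring, then pyran ring, all in one flask. West half: diene plus cyclobutenone gives the cyclohexene/cyclobutanone, then the γ-lactone, then the dihydropyran. The lactone enolate is then added to the bicyclic lactone, water is lost, and the ten-membered ring is opened oxidatively last.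
- **Enabling feature.** In the tetrahydrofuran ring, the carbons C(=C), CH2 and CH(O-pyran) form a three-carbon unit at the oxidation level of a cyclopropenone. The ring oxygen sits on the CH directly attached to that unit. A 2-(1-hydroxyalkyl)cyclopropenone can therefore take up that C–O pair and grow into the five-membered ring.
- **Stereoconvergence.** The same unit makes both ring-fusion CH centres labile at the butenolide stage (acidic γ-H, reversible oxa-Michael addition). A mixture of carbinol epimers is thus funnelled into the one cis-fused isomer whose pyran chair holds CH3 and CH2 equatorial.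
- **Stereochemistry.** Both CH(CH3)–O centres come from (R)-hex-5-en-2-ol. The two furopyran fusion centres are set by thermodynamic relay from the methyl carbinol. The two butyrolactone centres come from a catalyst-controlled Diels–Alder reaction (cis by suprafacial addition, retention in the Baeyer–Villiger step). The E-alkene is reached by equilibration.

Key step: step 7

Assumption: the (S)-oxazaborolidinium catalyst is taken to shield cyclobutenone as it does other cyclic enones; if the opposite face is shielded, the equally available (R)-catalyst is used.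

Step 1
Reactants: 1 (R)-hex-5-en-2-ol
Product: 2 (R)-tert-butyl(hex-5-en-2-yloxy)dimethylsilane
Conditions: TBSCl, imidazole, DMF, 0 °C to rt
Reagents that add atoms: tert-butyldimethylsilyl chloride, CC(C)(C)[Si](C)(C)Cl
Why: Standard silyl ether protection of a secondary alcohol, which does not touch the carbinol centre.

Step 2
Reactants: 2 (R)-tert-butyl(hex-5-en-2-yloxy)dimethylsilane
Product: 4 (R)-4-(tert-butyldimethylsilyloxy)pentanal, via ozonide 3 (not isolated)
Conditions: O3, CH2Cl2, −78 °C; then Me2S, −78 °C to rt
Reagents that add atoms: ozone, [O-][O+]=O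
Why: Ozonolysis with reductive work-up cleaves only the terminal alkene and leaves the silyl ether and the remote stereocentre intact.

Step 3
Reactants: 5 1,3-dichloroacetone; 6 2,2-dimethylpropane-1,3-diol
Product: 7 2,2-bis(chloromethyl)-5,5-dimethyl-1,3-dioxane
Conditions: p-TsOH·H2O (cat.), benzene, reflux, Dean–Stark trap
Reagents that add atoms: none
Why: Acid-catalysed ketalisation with azeotropic removal of water, helped by the gem-dimethyl effect of the diol.

Step 4
Reactants: 7 2,2-bis(chloromethyl)-5,5-dimethyl-1,3-dioxane
Product: 9 6,6-dimethyl-4,8-dioxaspiro[2.5]oct-1-ene (cyclopropenone ketal), via sodium cyclopropenide 8 (not isolated)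
Conditions: NaNH2 (3 equiv), liquid NH3, −50 to −33 °C; then NH4Cl
Reagents that add atoms: none
Why: Base-induced 1,3-elimination closes the chlorocyclopropane and 1,2-dehydrochlorination gives the cyclopropene (the known double dehydrochlorination route to cyclopropenone ketals), while the third equivalent of base holds the product as its sodium salt until the quench.

Step 5
Reactants: 9 cyclopropenone ketal; 4 (R)-4-(tert-butyldimethylsilyloxy)pentanal
Product: 11 (4R)-4-(tert-butyldimethylsilyloxy)-1-(6,6-dimethyl-4,8-dioxaspiro[2.5]oct-1-en-1-yl)pentan-1-ol (both C1 epimers), via lithiated ketal 10 (not isolated)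
Conditions: n-BuLi, TMEDA, THF, −78 °C; then 4, −78 °C; aq NH4Cl
Reagents that add atoms: none
Why: Deprotonation of the acidic vinylic C–H of the ketal and 1,2-addition of the vinyllithium to the aldehyde, with no control needed at the new carbinol centre because step 7 erases and resets it.

Step 6
Reactants: 11 ketal carbinol (both epimers)
Product: 12 2-[(4R)-1,4-dihydroxypentyl]cycloprop-2-en-1-one (both carbinol epimers)
Conditions: 48 % aq HF, MeCN, 0 °C to rt
Reagents that add atoms: water, O
Why: Acid hydrolysis of the very labile cyclopropenone ketal (it passes through an aromatic hydroxycyclopropenylium ion) and acid/fluoride desilylation should occur under the same conditions.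

Step 7
Reactants: 12 2-[(4R)-1,4-dihydroxypentyl]cycloprop-2-en-1-one (both carbinol epimers)
Product: 15 (3aS,5R,7aS)-5-methylhexahydro-2H-furo[3,2-b]pyran-2-one, via ketene ylide 13 (not isolated), via butenolide 14 (not isolated)
Conditions: PPh3 (5 mol %), MeCN, rt; then DBU (30 mol %), 50 °C
Reagents that add atoms: none
Why: PPh3 adds reversibly to the alkyl-bearing ring carbon of 12, the strained C(=O)–C bond to that carbon breaks to give ketene ylide 13, the neighbouring carbinol OH adds to the ketene carbon and PPh3 is expelled, so that the three-membered ring (C=O, =CH, =C) takes up the carbinol CH and its O and becomes the five-membered butenolide 14, after which DBU triggers oxa-Michael addition of the remote secondary OH. The closest known reaction types are the phosphine-catalysed ring expansion of hydroxymethyl-substituted cyclopropenones to butenolides and the base-mediated intramolecular oxa-Michael addition to butenolides. The furanone ring closes by 5-exo-dig addition of OH to the ketene and the pyran ring by 6-exo-trig conjugate addition. The tether allows only a cis ring fusion, so the pyran-O-bearing CH follows the lactone-O-bearing CH, and the latter is reset because DBU epimerises 14 through its furanolate and the oxa-Michael step is reversible, so that the existing (R)-methyl carbinol centre selects, under thermodynamic control, the isomer whose pyran chair carries CH3 and CH2C=O equatorial and only the C–O bond axial. The step needs capture of the ketene by the proximal OH (five- against eight-membered ring) and cleavage of the ring bond to the substituted carbon, which is secured because only that ylide can be intercepted intramolecularly, whereas phosphine addition at the other carbon is reversible and unproductive.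

Step 8
Reactants: 4 (R)-4-(tert-butyldimethylsilyloxy)pentanal
Product: 16 (R)-tert-butyl(hex-5-yn-2-yloxy)dimethylsilane
Conditions: dimethyl (1-diazo-2-oxopropyl)phosphonate, K2CO3, MeOH, 0 °C to rt
Reagents that add atoms: dimethyl (1-diazo-2-oxopropyl)phosphonate, CC(=O)C(=[N+]=[N-])P(=O)(OC)OC
Why: Ohira–Bestmann variant of the Seyferth–Gilbert homologation turns the aldehyde into the terminal alkyne under mild base that tolerates the silyl ether.

Step 9
Reactants: 16 (R)-tert-butyl(hex-5-yn-2-yloxy)dimethylsilane
Product: 17 (R)-tert-butyldimethyl[(5-methylidenehept-6-en-2-yl)oxy]silane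
Conditions: ethylene (1 atm), second-generation Grubbs catalyst RuCl2(=CHPh)(PCy3)(H2IMes) (5 mol %), toluene, 80 °C
Reagents that add atoms: ethylene, C=C
Why: Cross enyne metathesis of a terminal alkyne with ethylene gives the 2-substituted 1,3-butadiene directly.

Step 10
Reactants: 18 3-bromocyclobutanone
Product: 19 cyclobut-2-en-1-one
Conditions: n-Bu3N, neat, rt, product distilled under reduced pressure into a cold trap
Reagents that add atoms: none
Why: E1cB dehydrobromination of a β-bromo ketone, with removal of the volatile enone limiting its polymerisation.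

Step 11
Reactants: 17 diene; 19 cyclobut-2-en-1-one
Product: 20 (1S,6S)-3-[(3R)-3-(tert-butyldimethylsilyloxy)butyl]bicyclo[4.2.0]oct-3-en-7-one
Conditions: (S)-3,3-diphenyl-1-(o-tolyl)tetrahydro-1H,3H-pyrrolo[1,2-c][1,3,2]oxazaborole (20 mol %), HNTf2 (18 mol %), CH2Cl2, −78 °C
Reagents that add atoms: none
Why: In this enantioselective oxazaborolidinium-catalysed Diels–Alder reaction of a strained cyclic enone, the para rule joins the diene terminus next to the alkyl group to the enone β-carbon, suprafacial addition fixes the cis fusion, and the catalyst-shielded enone face sets both new stereocentres.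

Step 12
Reactants: 20 bicyclic cyclobutanone
Product: 21 (3aS,7aS)-5-[(3R)-3-(tert-butyldimethylsilyloxy)butyl]-3a,4,7,7a-tetrahydro-1-benzofuran-2(3H)-one
Conditions: 30 % aq H2O2, AcOH, 0 °C
Reagents that add atoms: hydrogen peroxide, OO
Why: In this strain-accelerated Baeyer–Villiger oxidation the more substituted bridgehead carbon migrates with retention, under conditions that do not epoxidise the trisubstituted alkene.

Step 13
Reactants: 21 cyclohexene lactone
Product: 23 (3aS,7aS)-5-[(3R)-3-(tert-butyldimethylsilyloxy)butyl]-6-hydroxyhexahydro-1-benzofuran-2(3H)-one (isomers at C5 and C6), via alkylborane 22 (not isolated)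
Conditions: BH3·SMe2, THF, 0 °C; then NaBO3·4H2O, THF/H2O, rt
Reagents that add atoms: sodium perborate, [Na+].[Na+].O[B-]1(O)OO[B-](O)(O)OO1
Why: Hydroboration–oxidation places boron on the less substituted alkene carbon faster than the lactone is reduced, and the two new centres need no control because steps 14 and 15 destroy them.

Step 14
Reactants: 23 secondary alcohol (isomers)
Product: 24 (3aS,7aS)-5-[(3R)-3-(tert-butyldimethylsilyloxy)butyl]hexahydro-1-benzofuran-2,6-dione (epimers at C5)
Conditions: Dess–Martin periodinane, CH2Cl2, 0 °C to rt
Reagents that add atoms: none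
Why: Dess–Martin oxidation works without base and so avoids β-elimination of the lactone carboxylate from the new β-acyloxy ketone.

Step 15
Reactants: 24 keto lactone
Product: 26 (3aS,7R,9aS)-7-methyl-3,3a,4,5,6,7,9,9a-octahydro-2H-furo[3,2-g]chromen-2-one (tricyclic enol-ether lactone, C4a=C8a), via hydroxy ketone 25 (not isolated)
Conditions: HF·pyridine, THF, 0 °C to rt; then PPTS (cat.), 4 Å molecular sieves, benzene, 50 °C
Reagents that add atoms: none
Why: After desilylation, the known acid-catalysed cyclodehydration of 2-(3-hydroxyalkyl)cyclohexanones (six-membered hemiketal, then loss of water) gives the more substituted ring-fusion enol ether, which masks the future ketone and ester in one C=C bond.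

Step 16
Reactants: 26 tricyclic enol-ether lactone; 15 bicyclic lactone
Product: 28 3-[(3aS,5R,7aS)-2-hydroxy-5-methylhexahydro-2H-furo[3,2-b]pyran-2-yl] derivative of 26 (isomers at C3 and at the hemiketal carbon, in equilibrium with the open hydroxy β-keto lactone), via lithium enolate 27 (not isolated)
Conditions: LiN(i-Pr)2, THF, −78 °C; then 15, −78 °C; aq NH4Cl
Reagents that add atoms: none
Why: In this crossed Claisen-type addition of a lactone enolate to a γ-lactone carbonyl (the reaction type of the self-condensation of γ-butyrolactone) the tetrahedral alkoxide should persist at low temperature, 26 has no other acidic or electrophilic site, and the new centres vanish in step 17.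

Step 17
Reactants: 28 hemiketal adduct
Product: 29 (E)-3-[(3aS,5R,7aS)-5-methylhexahydro-2H-furo[3,2-b]pyran-2-ylidene] derivative of 26
Conditions: PPTS (cat.), 4 Å molecular sieves, benzene, 50 °C
Reagents that add atoms: none
Why: In this acid-catalysed dehydration of the β-hydroxy lactone (cyclic hemiketal) to the push–pull alkene, reversible protonation at the lactone α-carbon lets the geometry settle on the E isomer, in which the small ring O rather than the CH2 faces the substituted lactone β-carbon and the C–O and C=O dipoles are opposed.

Step 18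
Reactants: 29 alkylidene bis-enol ether
Product: 31 cordycicadin C, via ozonide 30 (not isolated)
Conditions: O3 (1 equiv, titrated CH2Cl2 solution), CH2Cl2, −78 °C; then Me2S, −78 °C to rt
Reagents that add atoms: ozone, [O-][O+]=O
Why: This ring-expanding oxidative cleavage of a bicyclic enol ether to a keto lactone turns the shared C=C bond into the ketone and the ester carbonyl of the ten-membered ring, and the electron-rich tetrasubstituted enol ether should react well before the acceptor-substituted enol ether.

**Compound list**
1 | (R)-hex-5-en-2-ol | C[C@@H](O)CCC=C | starting material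
2 | (R)-tert-butyl(hex-5-en-2-yloxy)dimethylsilane | C[C@@H](O[Si](C)(C)C(C)(C)C)CCC=C | intermediate
3 | 3-[(3R)-3-(tert-butyldimethylsilyloxy)butyl]-1,2,4-trioxolane (ozonide) | C[C@@H](O[Si](C)(C)C(C)(C)C)CCC1OCOO1 | intermediate
4 | (R)-4-(tert-butyldimethylsilyloxy)pentanal | C[C@@H](O[Si](C)(C)C(C)(C)C)CCC=O | intermediate
5 | 1,3-dichloroacetone | O=C(CCl)CCl | starting material
6 | 2,2-dimethylpropane-1,3-diol | OCC(C)(C)CO | starting material
7 | 2,2-bis(chloromethyl)-5,5-dimethyl-1,3-dioxane | CC1(C)COC(CCl)(CCl)OC1 | intermediate
8 | sodium salt of 9 | [Na]C1=CC12OCC(C)(C)CO2 | intermediate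
9 | 6,6-dimethyl-4,8-dioxaspiro[2.5]oct-1-ene | CC1(C)COC2(C=C2)OC1 | intermediate
10 | 1-lithio derivative of 9 | [Li]C1=CC12OCC(C)(C)CO2 | intermediate
11 | (4R)-4-(tert-butyldimethylsilyloxy)-1-(6,6-dimethyl-4,8-dioxaspiro[2.5]oct-1-en-1-yl)pentan-1-ol, both C1 epimers | C[C@@H](O[Si](C)(C)C(C)(C)C)CCC(O)C1=CC12OCC(C)(C)CO2 | intermediate
12 | 2-[(4R)-1,4-dihydroxypentyl]cycloprop-2-en-1-one, both carbinol epimers | C[C@@H](O)CCC(O)C1=CC1=O | intermediate
13 | ketene ylide from 12 and PPh3 | C[C@@H](O)CCC(O)C(C=C=O)=P(c1ccccc1)(c1ccccc1)c1ccccc1 | intermediate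
14 | 5-[(3R)-3-hydroxybutyl]furan-2(5H)-one, interconverting C5 epimers | C[C@@H](O)CCC1OC(=O)C=C1 | intermediate
15 | (3aS,5R,7aS)-5-methylhexahydro-2H-furo[3,2-b]pyran-2-one | O=C1C[C@@H]2O[C@H](C)CC[C@@H]2O1 | intermediate
16 | (R)-tert-butyl(hex-5-yn-2-yloxy)dimethylsilane | C[C@@H](O[Si](C)(C)C(C)(C)C)CCC#C | intermediate
17 | (R)-tert-butyldimethyl[(5-methylidenehept-6-en-2-yl)oxy]silane | C[C@@H](O[Si](C)(C)C(C)(C)C)CCC(=C)C=C | intermediate
18 | 3-bromocyclobutanone | O=C1CC(Br)C1 | starting material
19 | cyclobut-2-en-1-one | O=C1C=CC1 | intermediate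
20 | (1S,6S)-3-[(3R)-3-(tert-butyldimethylsilyloxy)butyl]bicyclo[4.2.0]oct-3-en-7-one | O=C1C[C@@H]2CC(CC[C@@H](C)O[Si](C)(C)C(C)(C)C)=CC[C@H]12 | intermediate
21 | (3aS,7aS)-5-[(3R)-3-(tert-butyldimethylsilyloxy)butyl]-3a,4,7,7a-tetrahydro-1-benzofuran-2(3H)-one | O=C1C[C@@H]2CC(CC[C@@H](C)O[Si](C)(C)C(C)(C)C)=CC[C@@H]2O1 | intermediate
22 | 6-boranyl derivative (alkylborane), isomers at C5 and C6 | O=C1C[C@@H]2CC(CC[C@@H](C)O[Si](C)(C)C(C)(C)C)C(B)C[C@@H]2O1 | intermediate
23 | 6-hydroxy lactone, isomers at C5 and C6 | O=C1C[C@@H]2CC(CC[C@@H](C)O[Si](C)(C)C(C)(C)C)C(O)C[C@@H]2O1 | intermediate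
24 | (3aS,7aS)-5-[(3R)-3-(tert-butyldimethylsilyloxy)butyl]hexahydro-1-benzofuran-2,6-dione, epimers at C5 | O=C1C[C@@H]2CC(CC[C@@H](C)O[Si](C)(C)C(C)(C)C)C(=O)C[C@@H]2O1 | intermediate
25 | (3aS,7aS)-5-[(3R)-3-hydroxybutyl]hexahydro-1-benzofuran-2,6-dione (in equilibrium with its hemiketal) | O=C1C[C@@H]2CC(CC[C@@H](C)O)C(=O)C[C@@H]2O1 | intermediate
26 | (3aS,7R,9aS)-7-methyl-3,3a,4,5,6,7,9,9a-octahydro-2H-furo[3,2-g]chromen-2-one | C[C@@H]1CCC2=C(O1)C[C@@H]3OC(=O)C[C@@H]3C2 | intermediate
27 | lithium enolate of 26 | C[C@@H]1CCC2=C(O1)C[C@@H]3OC(O[Li])=C[C@@H]3C2 | intermediate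
28 | hemiketal adduct of 26 and 15, isomers at the lactone α-carbon and at the hemiketal carbon | C[C@@H]1CCC2=C(O1)C[C@@H]3OC(=O)C(C4(O)C[C@@H]5O[C@H](C)CC[C@@H]5O4)[C@@H]3C2 | intermediate
29 | (E)-alkylidene bis-enol ether | C[C@@H]1CCC2=C(O1)C[C@@H]3OC(=O)/C(=C4\C[C@@H]5O[C@H](C)CC[C@@H]5O4)[C@@H]3C2 | intermediate
30 | ozonide (1,2,4-trioxolane) across the former chromene C=C bond of 29 | C[C@@H]1CCC23OOC(O1)(O2)C[C@@H]4OC(=O)/C(=C5\C[C@@H]6O[C@H](C)CC[C@@H]6O5)[C@@H]4C3 | intermediate
31 | cordycicadin C | C[C@@H]1CCC(=O)C[C@H]2/C(=C3/C[C@@H]4O[C@H](C)CC[C@@H]4O3)C(=O)O[C@H]2CC(=O)O1 | target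

**Totals**
- Total step count: 18.
- Longest linear sequence: 12 (steps 1, 2, 8, 9, 11, 12, 13, 14, 15, 16, 17, 18).

**Steps most likely to fail**

Step 16. Proton transfer from the α-CH2 of 15 to enolate 27 may outrun carbonyl addition. It would be followed by retro-oxa-Michael opening of 15 and conjugate addition of the enolate to the butenolide so formed.
The fallback sets out from 15 and 26 and returns at 29. Aminolysis of 15 with MeNH(OMe)·HCl and i-PrMgCl should give the Weinreb amide F1, whose free secondary alcohol is silylated (TESCl, imidazole) to the triethylsilyl ether F2. Enolate 27 is acylated by F2, whose α-hydrogens are less acidic than those of a lactone and whose chelated tetrahedral adduct does not collapse early. This gives the β-keto lactone F3. HF·pyridine followed by PPTS and 4 Å molecular sieves then removes the silyl group and closes the enol ether to 29.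

Step 11. The catalyst may discriminate poorly between the two faces of the small, flat enone, or the strong acid may polymerise cyclobutenone.
The fallback sets out from 17 and 19 and returns at 21. It moves the stereochemical decision from the cycloaddition to the oxidation. The uncatalysed Diels–Alder reaction (CH2Cl2, rt) should give 20 together with the (1R,6R)-cyclobutanone F4. A Baeyer–Villiger monooxygenase (cyclohexanone monooxygenase, O2, NADPH recycling) is known to turn antipodal fused cyclobutanones into regioisomeric lactones. Thus 20 should give 21, and F4 should give the regioisomeric lactone F5 with oxygen next to the CH2 group. The two differ in constitution and can be separated by chromatography. An enantiocomplementary monooxygenase is used if the pairing is reversed.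

Step 7. The free cyclopropenone diol may be lost during the aqueous deprotection. Alternatively, the ketene may be intercepted intermolecularly, which leads to oligomers before the ring can grow.
The fallback sets out from 4 and returns at 14. Addition of CH2=CHMgBr gives the allylic alcohol F6 (both epimers), and acryloyl chloride with Et3N gives the acrylate F7. Ring-closing metathesis with the second-generation Grubbs catalyst gives the silylated butenolide F8, and HF·pyridine gives 14. The DBU equilibration of step 7 then carries 14 on to 15 unchanged.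

**Further compounds**
F1 | step 16 | 2-[(2S,3S,6R)-3-hydroxy-6-methyloxan-2-yl]-N-methoxy-N-methylacetamide | CON(C)C(=O)C[C@@H]1O[C@H](C)CC[C@@H]1O
F2 | step 16 | triethylsilyl ether of F1 | CON(C)C(=O)C[C@@H]1O[C@H](C)CC[C@@H]1O[Si](CC)(CC)CC
F3 | step 16 | β-keto lactone from 27 and F2 (epimers at the lactone α-carbon) | C[C@@H]1CCC2=C(O1)C[C@@H]3OC(=O)C(C(=O)C[C@@H]4O[C@H](C)CC[C@@H]4O[Si](CC)(CC)CC)[C@@H]3C2
F4 | step 11 | (1R,6R)-3-[(3R)-3-(tert-butyldimethylsilyloxy)butyl]bicyclo[4.2.0]oct-3-en-7-one | O=C1C[C@H]2CC(CC[C@@H](C)O[Si](C)(C)C(C)(C)C)=CC[C@@H]12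
F5 | step 11 | regioisomeric cis-fused lactone from F4 (oxygen inserted next to CH2) | O=C1OC[C@H]2CC(CC[C@@H](C)O[Si](C)(C)C(C)(C)C)=CC[C@@H]12
F6 | step 7 | (6R)-6-(tert-butyldimethylsilyloxy)hept-1-en-3-ol, both C3 epimers | C[C@@H](O[Si](C)(C)C(C)(C)C)CCC(O)C=C
F7 | step 7 | acrylate of F6 | C[C@@H](O[Si](C)(C)C(C)(C)C)CCC(OC(=O)C=C)C=C
F8 | step 7 | 5-[(3R)-3-(tert-butyldimethylsilyloxy)butyl]furan-2(5H)-one, both C5 epimers | C[C@@H](O[Si](C)(C)C(C)(C)C)CCC1OC(=O)C=C1
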